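All constants come from no measurement; the rest is arithmetic.

Follow the coupling partner.

    substrate + coupling partner → target, rate k1*[substrate]^1.5*[coupling partner] (k1 = 0.989 L¹·⁵ mol⁻¹·⁵ min⁻¹, Ea1 = 58.0 kJ mol⁻¹)
    target ⇌ isomer of the product (K2 = 1.21, k2 = 0.429 min⁻¹, Ea2 = 97.0 kJ mol⁻¹, ΔH2 = −10.0 kJ mol⁻¹)
    coupling partner → decomposed reagent (k3 = 0.198 min⁻¹, Ea3 = 101 kJ mol⁻¹)
    (constants at 40 °C)

| flask | substrate | coupling partner | temperature | time | remark |
|---|---|---|---|---|---|
| zeta | 1.0 M | 0.600 M | 40 °C | 6.0 min |  |
| epsilon | 1.0 M | 0.600 M | 90 °C | 6.0 min |  |
| theta | 1.0 M | 0.600 M |  | 6.0 min | at 40 °C until 3.0 min, from then on at 90 °C |
| beta | 1.0 M | 0.600 M | 65 °C | 6.0 min |  |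

- the constants hold at 40 °C; other temperatures follow from the activation energies and enthalpies

- which flask leads in amount of target, in percent of the substrate charged ("all alike" within 1.5 percentage points) (zeta / epsilon / theta / beta / all alike)
- how much target is there at the end, in percent of the substrate charged: zeta
- how much target is there at the end, in percent of the substrate charged: epsilon
- how much target is there at the end, in percent of the substrate charged: theta
- how much target is there at the end, in percent of the substrate charged: beta

- Two steps consume the coupling partner, and both are first order in it, so you can treat its fate as a race of half-lives. At the full substrate charge and 40 °C, the half-life is 0.701 min by the coupling and 3.50 min by the decomposition.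
- The ratio of those half-lives is a selectivity factor of 4.99, and the coupling partner's own amount cancels from it. From this factor comes the partner's share, 0.833, which is the fraction of the coupling partner being consumed at that moment that becomes target rather than decomposed reagent.
- In the first instants of zeta and theta, the coupling wins the race because its half-life is shorter than the decomposition's. Multiplying the share by the partner charge per substrate charge gives 0.500 of the substrate charge converted. I take this as a ceiling, since the share falls as substrate is used.
- In the middle of zeta, the combined half-life of the partner starts at 0.584 min. By 3.0 min that pace would allow 5.14 half-lives and leave 0.0284 of the partner's own charge. That is a lower bound, because the pace falls with the substrate.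
- Meanwhile the isomerisation relaxes with a half-life of 0.885 min, so in zeta the converted material tends to a target fraction of 0.452. Applying that fraction to the ceiling on conversion gives my figure for target in zeta, 0.226 of the substrate charge, which is an estimate and no bound.
- Heat changes the race: from 40 °C to 90 °C the decomposition speeds up 210-fold and the coupling 21-fold. In epsilon the selectivity factor therefore starts at 0.514, the share at 0.340 and the ceiling at 0.204 of the substrate charge.
- At the end of theta, heat meets just the partner left at the change, so I expect theta to convert about as much as zeta. The isomerisation is exothermic, so heat should then move material back toward target. My reckoning gives no figure for that shift, but it puts theta first and epsilon low.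
- The forecast names theta, with target at 21.2% in zeta, 10.7% in epsilon, 24.9% in theta and 16.5% in beta. Its ground for the lead is: “Theta leads because it makes most of its product cold and then heats”. My zeta estimate differs from the forecast's number and stands above it.
- The simulation gives theta as the leader, with target at 21.4% in zeta, 10.7% in epsilon, 25.0% in theta and 16.5% in beta.
- Theta has lost 43 percentage points of its substrate, under the ceiling of 0.500. The neighbouring flask is theta with 1.0 M of coupling partner. The share contains no partner, so it starts at 0.833 again, while the ceiling grows with the charge to 0.833 of the substrate charge. That neighbour ends with 37.8% of its substrate left, so it has lost 62 points, again under the ceiling, and it holds 36.3% as target.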